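**Retrosynthetic overview**
1. The target comes from its hexabenzyl ether 17 by hydrogenolysis. 17 is cut at the 3',3''' biaryl bond into two ring B iodides: flavanone 12 (used as its boronate) and (2R,3R)-3-hydroxyflavanone 15.
2. 15 comes from 12 by Rubottom oxidation. One (S)-flavanone iodide serves both halves, because C2 has the same spatial sense in both units of the target.
3. 12 comes from (S)-β-lactone 5 by ring expansion: 3,5-bis(benzyloxy)benzyne is inserted into the acyl C–O bond, so the four-membered lactone becomes the six-membered ring C with ring A fused to it. The aryne is made from resorcinol through iodonium salt 8.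
4. 5 comes from 4-(benzyloxy)-3-iodobenzaldehyde 4 and ketene by catalytic asymmetric aldol-lactonisation, which sets C2. 4 comes from 2-iodophenol by benzylation and Rieche formylation.
5. Ring order: the β-lactone first, then ring C (with ring A attached in the same step), then the bond between the two rings B.

Assumption: O-trimethylsilylquinidine is taken to give the (S)-lactone; its quinine-derived pseudoenantiomer is used if the sense proves opposite.

**Route**

Step 1
Reactants: 1 2-iodophenol
Product: 2 1-(benzyloxy)-2-iodobenzene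
Conditions: BnBr, K2CO3, DMF, rt
Reagents that add atoms: benzyl bromide, BrCc1ccccc1
Why: Williamson ether synthesis, in which the phenoxide displaces bromide and the phenol is masked as an ether that survives all later steps and leaves by hydrogenolysis.

Step 2
Reactants: 2 1-(benzyloxy)-2-iodobenzene
Product: 4 4-(benzyloxy)-3-iodobenzaldehyde, via chloro(methoxy)methyl arene 3 (not isolated)
Conditions: Cl2CHOMe, TiCl4, CH2Cl2, −78 to 0 °C; then H2O
Reagents that add atoms: dichloromethyl methyl ether, COC(Cl)Cl; water, O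
Why: Rieche formylation (Friedel–Crafts type), in which the TiCl4-activated electrophile attacks para to the benzyloxy group (meta to iodine) and hydrolysis of 3 on work-up releases the aldehyde.

Step 3
Reactants: 4 4-(benzyloxy)-3-iodobenzaldehyde
Product: 5 (S)-4-[4-(benzyloxy)-3-iodophenyl]oxetan-2-one
Conditions: AcCl, iPr2NEt, O-trimethylsilylquinidine (10 mol%), LiClO4, Et2O/CH2Cl2, −78 °C; product kept below 0 °C and not chromatographed
Reagents that add atoms: acetyl chloride, CC(Cl)=O
Why: Wynberg-type catalytic asymmetric ketene–aldehyde aldol-lactonisation (a stepwise formal [2+2]), in which the chiral ammonium enolate from in-situ ketene adds to one face of the LiClO4-activated aldehyde and closes to the lactone, setting the (S) centre under catalyst control.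

Step 4
Reactants: 6 resorcinol
Product: 7 1,3-bis(benzyloxy)benzene
Conditions: BnBr, K2CO3, DMF, 60 °C
Reagents that add atoms: benzyl bromide, BrCc1ccccc1
Why: Double Williamson ether synthesis, giving ethers that later steer the aryne regiochemistry and are removed in the final hydrogenolysis.

Step 5
Reactants: 7 1,3-bis(benzyloxy)benzene
Product: 8 [2,4-bis(benzyloxy)phenyl](mesityl)iodonium tosylate
Conditions: MesI(OH)OTs, CF3CH2OH/CH2Cl2, rt
Reagents that add atoms: [hydroxy(tosyloxy)iodo]mesitylene, Cc1cc(C)c(I(O)OS(=O)(=O)c2ccc(C)cc2)c(C)c1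
Why: Electrophilic aromatic substitution by the trivalent-iodine reagent (Koser-type arene iodination) at C4, para to one benzyloxy group and ortho to the other, gives an iodonium salt whose mesityl group has no ortho hydrogen, so later elimination can only occur on the dialkoxy ring.

Step 6
Reactants: 5 (S)-4-[4-(benzyloxy)-3-iodophenyl]oxetan-2-one; 8 [2,4-bis(benzyloxy)phenyl](mesityl)iodonium tosylate
Product: 12 (S)-5,7-bis(benzyloxy)-2-[4-(benzyloxy)-3-iodophenyl]chroman-4-one, via lithium alkoxide Weinreb amide 9 (not isolated), via 3,5-bis(benzyloxy)benzyne 10 (not isolated), via lithium hemiaminal chelate 11 (not isolated)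
Conditions: MeNHOMe (1.0 equiv), n-BuLi (1.0 equiv), THF, −78 °C, then 5; then 8 (1.5 equiv), LiN(SiMe3)2 (1.6 equiv), −78 to 0 °C; then 1 M HCl, 0 °C
Reagents that add atoms: none
Why: Proposed new method: a relay ring expansion that turns the four-membered lactone into the six-membered chromanone by net insertion of an aryne into the acyl C–O bond – LiN(Me)OMe opens the strained lactone at the acyl carbon to alkoxide 9, this alkoxide adds to aryne 10 (released from 8 by ortho-deprotonation and loss of iodomesitylene) at the carbon meta to both benzyloxy groups, and the resulting aryllithium closes 6-exo onto the Weinreb amide to chelate 11, which hides the ketone from base until the acid quench; the carbinol C–O bond is never broken, so the (S) centre is carried over unchanged, the aryl iodide is inert to the amide bases, and the closest known reaction types are aryne σ-insertion into the N–C(O) bond of amides and β-lactams and the aryne–salicylate annulation to xanthones.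

Step 7
Reactants: 12 (S)-5,7-bis(benzyloxy)-2-[4-(benzyloxy)-3-iodophenyl]chroman-4-one
Product: 15 (2R,3R)-5,7-bis(benzyloxy)-2-[4-(benzyloxy)-3-iodophenyl]-3-hydroxychroman-4-one, via trimethylsilyl enol ether 13 (not isolated), via 3-(trimethylsilyloxy) ketone 14 (not isolated)
Conditions: TMSOTf, Et3N, CH2Cl2, 0 °C; then DMDO (1.05 equiv), acetone, −40 to 0 °C; then 1 M HCl, THF, 0 °C
Reagents that add atoms: dimethyldioxirane, CC1(C)OO1
Why: Rubottom oxidation on one half of the batch of 12, in which soft enolisation gives 13 without opening ring C, dimethyldioxirane epoxidises the electron-rich enol ether (much faster than it oxidises the aryl iodide) on the face anti to the C2 aryl group and silyl migration gives 14, so the new hydroxyl is trans to the aryl group, (2R,3R), which is also the thermodynamically preferred C3 epimer (C2 is unchanged in space; only its descriptor changes).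

Step 8
Reactants: 12 (S)-5,7-bis(benzyloxy)-2-[4-(benzyloxy)-3-iodophenyl]chroman-4-one; 15 (2R,3R)-5,7-bis(benzyloxy)-2-[4-(benzyloxy)-3-iodophenyl]-3-hydroxychroman-4-one
Product: 17 (2R,3R)-5,7-bis(benzyloxy)-2-{6,6'-bis(benzyloxy)-3'-[(2S)-5,7-bis(benzyloxy)-4-oxochroman-2-yl]-[1,1'-biphenyl]-3-yl}-3-hydroxychroman-4-one, via pinacol boronate 16 (not isolated)
Conditions: 12, B2pin2 (1.05 equiv), Pd(OAc)2 (3 mol%), XPhos (6 mol%), KOAc, dioxane, 70 °C; then 15, degassed 0.5 M aq K3PO4, 40 °C
Reagents that add atoms: none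
Why: One-pot Miyaura borylation and Suzuki–Miyaura cross-coupling, in which the other half of 12 is converted into boronate 16 and coupled with iodide 15 by the same XPhos-ligated palladium catalyst, which joins di-ortho-substituted partners at low temperature under weak bases, so that no stereocentre is formed and the base-sensitive C2 and C3 centres are exposed only briefly.

Step 9
Reactants: 17 hexabenzyl ether of the target
Product: 18 CNP0201582.1, (2S)-naringenin-(3'→3''')-(2R,3R)-dihydrokaempferol
Conditions: H2 (1 atm), 10% Pd/C, EtOAc/MeOH, rt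
Reagents that add atoms: none
Why: Catalytic hydrogenolysis cleaves the six benzyl ethers under neutral conditions that leave the aryl ketones, the ring C benzylic C2–O bonds and the base-sensitive C2 and C3 stereocentres untouched.

**Compound list**
1 | 2-iodophenol | Oc1ccccc1I | starting material
2 | 1-(benzyloxy)-2-iodobenzene | Ic1ccccc1OCc1ccccc1 | intermediate
3 | 1-(benzyloxy)-4-[chloro(methoxy)methyl]-2-iodobenzene (not isolated, configuration at the CHCl centre undefined) | COC(Cl)c1ccc(OCc2ccccc2)c(I)c1 | intermediate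
4 | 4-(benzyloxy)-3-iodobenzaldehyde | O=Cc1ccc(OCc2ccccc2)c(I)c1 | intermediate
5 | (S)-4-[4-(benzyloxy)-3-iodophenyl]oxetan-2-one | O=C1C[C@@H](c2ccc(OCc3ccccc3)c(I)c2)O1 | intermediate
6 | resorcinol | Oc1cccc(O)c1 | starting material
7 | 1,3-bis(benzyloxy)benzene | c1cc(OCc2ccccc2)cc(OCc2ccccc2)c1 | intermediate
8 | [2,4-bis(benzyloxy)phenyl](mesityl)iodonium tosylate | Cc1cc(C)c([I+]c2ccc(OCc3ccccc3)cc2OCc2ccccc2)c(C)c1.Cc1ccc(S(=O)(=O)[O-])cc1 | intermediate
9 | lithium (S)-1-[4-(benzyloxy)-3-iodophenyl]-3-[methoxy(methyl)amino]-3-oxopropan-1-olate (not isolated) | [Li+].CON(C)C(=O)C[C@H]([O-])c1ccc(OCc2ccccc2)c(I)c1 | intermediate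
10 | 3,5-bis(benzyloxy)benzyne (not isolated) | C1#CC(OCc2ccccc2)=CC(OCc2ccccc2)=C1 | intermediate
11 | lithium (2S)-5,7-bis(benzyloxy)-2-[4-(benzyloxy)-3-iodophenyl]-4-[methoxy(methyl)amino]chroman-4-olate (not isolated, C4 configuration undefined) | [Li+].CON(C)C1([O-])C[C@@H](c2ccc(OCc3ccccc3)c(I)c2)Oc2cc(OCc3ccccc3)cc(OCc3ccccc3)c21 | intermediate
12 | (S)-5,7-bis(benzyloxy)-2-[4-(benzyloxy)-3-iodophenyl]chroman-4-one | O=C1C[C@@H](c2ccc(OCc3ccccc3)c(I)c2)Oc2cc(OCc3ccccc3)cc(OCc3ccccc3)c21 | intermediate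
13 | {[(2S)-5,7-bis(benzyloxy)-2-[4-(benzyloxy)-3-iodophenyl]-2H-chromen-4-yl]oxy}trimethylsilane (not isolated) | C[Si](C)(C)OC1=C[C@@H](c2ccc(OCc3ccccc3)c(I)c2)Oc2cc(OCc3ccccc3)cc(OCc3ccccc3)c21 | intermediate
14 | (2R,3R)-5,7-bis(benzyloxy)-2-[4-(benzyloxy)-3-iodophenyl]-3-(trimethylsilyloxy)chroman-4-one (not isolated) | Ic1cc([C@H]2Oc3cc(OCc4ccccc4)cc(OCc4ccccc4)c3C(=O)[C@@H]2O[Si](C)(C)C)ccc1OCc1ccccc1 | intermediate
15 | (2R,3R)-5,7-bis(benzyloxy)-2-[4-(benzyloxy)-3-iodophenyl]-3-hydroxychroman-4-one | Ic1cc([C@H]2Oc3cc(OCc4ccccc4)cc(OCc4ccccc4)c3C(=O)[C@@H]2O)ccc1OCc1ccccc1 | intermediate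
16 | (S)-5,7-bis(benzyloxy)-2-[4-(benzyloxy)-3-(4,4,5,5-tetramethyl-1,3,2-dioxaborolan-2-yl)phenyl]chroman-4-one (not isolated) | O=C1C[C@@H](c2ccc(OCc3ccccc3)c(B3OC(C)(C)C(C)(C)O3)c2)Oc2cc(OCc3ccccc3)cc(OCc3ccccc3)c21 | intermediate
17 | (2R,3R)-5,7-bis(benzyloxy)-2-{6,6'-bis(benzyloxy)-3'-[(2S)-5,7-bis(benzyloxy)-4-oxochroman-2-yl]-[1,1'-biphenyl]-3-yl}-3-hydroxychroman-4-one | O=C1C[C@@H](c2ccc(OCc3ccccc3)c(-c3cc([C@H]4Oc5cc(OCc6ccccc6)cc(OCc6ccccc6)c5C(=O)[C@@H]4O)ccc3OCc3ccccc3)c2)Oc2cc(OCc3ccccc3)cc(OCc3ccccc3)c21 | intermediate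
18 | CNP0201582.1, (2R,3R)-3,5,7-trihydroxy-2-{6,6'-dihydroxy-3'-[(2S)-5,7-dihydroxy-4-oxochroman-2-yl]-[1,1'-biphenyl]-3-yl}chroman-4-one | O=C1C[C@@H](c2ccc(O)c(-c3cc([C@H]4Oc5cc(O)cc(O)c5C(=O)[C@@H]4O)ccc3O)c2)Oc2cc(O)cc(O)c21 | target

**Step count and risks**
Total steps: 9. Longest linear sequence: 7 (steps 1, 2, 3, 6, 7, 8, 9).

Risk 1, step 6 (the proposed ring expansion). Likely failure modes are direct ipso O-arylation of the alkoxide by the iodonium salt, capture of the aryne by a nitrogen base, protonation of the aryllithium before it cyclises, and retro-aldol cleavage of 9. The fallback uses known chemistry only and no aryne; it sets out from 7 (with 4) and comes back at 12. Catalytic Friedel–Crafts acetylation of 7 (Ac2O, Sc(OTf)3 (10 mol%), LiClO4, MeNO2, 50 °C) gives 1-[2,4-bis(benzyloxy)phenyl]ethan-1-one F1. Ketone-directed ortho C–H borylation ([Ir(OMe)(cod)]2, AsPh3, B2pin2, octane, 120 °C) is chosen because an undirected borylation would attack the benzyl rings. It gives 1-[2,4-bis(benzyloxy)-6-(4,4,5,5-tetramethyl-1,3,2-dioxaborolan-2-yl)phenyl]ethan-1-one F2. Oxidation (NaBO3·4H2O, THF/H2O, rt) gives 1-[2,4-bis(benzyloxy)-6-hydroxyphenyl]ethan-1-one F3. Claisen–Schmidt condensation of F3 with aldehyde 4 (KOH, EtOH/THF, rt) gives (E)-3-[4-(benzyloxy)-3-iodophenyl]-1-[2,4-bis(benzyloxy)-6-hydroxyphenyl]prop-2-en-1-one F4. Oxa-Michael ring closure (NaOAc, EtOH, reflux) gives racemic 5,7-bis(benzyloxy)-2-[4-(benzyloxy)-3-iodophenyl]chroman-4-one F5, from which (S)-12 is separated by preparative chiral HPLC.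

Risk 2, step 3 (asymmetric lactonisation). The electron-rich aldehyde is a sluggish electrophile, and a β-lactone carrying a para-benzyloxyphenyl group can ionise and lose CO2. The enantiomeric excess may also fall short, and it can only be raised later by crystallising 12. The fallback sets out from 4 and comes back at 9, inside step 6. A catalytic asymmetric Mukaiyama aldol addition of 1-(tert-butylthio)-1-(trimethylsilyloxy)ethene to 4 (Ti(OiPr)4, (S)-BINOL or its antipode as required, Et2O, −20 °C, then 1 M HCl) gives S-tert-butyl (S)-3-[4-(benzyloxy)-3-iodophenyl]-3-hydroxypropanethioate F6. Aminolysis (MeNHOMe·HCl, AlMe3, CH2Cl2, 0 °C) gives (S)-3-[4-(benzyloxy)-3-iodophenyl]-3-hydroxy-N-methoxy-N-methylpropanamide F7. Deprotonation with LiN(SiMe3)2 (1.0 equiv, THF, −78 °C) gives 9, and the aryne stage of step 6 follows.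

Risk 3, step 8 (borylation and biaryl coupling). Both partners are base-sensitive. Ring C of either unit can open reversibly to the chalcone and so lose the C2 configuration, and the 3-hydroxy unit can epimerise or ring-contract. The ortho-alkoxy boronate can also protodeborylate. Any loss at C2 shows up as a diastereomer of 17, which can be separated. The fallback avoids base altogether; it sets out from 12 (with 15) and comes back at 17. Stannylation of 12 (Me3SnSnMe3, Pd(PPh3)4, toluene, 90 °C) gives (S)-5,7-bis(benzyloxy)-2-[4-(benzyloxy)-3-(trimethylstannyl)phenyl]chroman-4-one F8. Stille coupling of F8 with 15 (Pd(PPh3)4, CuI, DMF, 60 °C) gives 17.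

**Further compounds**
F1 | step 6 | 1-[2,4-bis(benzyloxy)phenyl]ethan-1-one | CC(=O)c1ccc(OCc2ccccc2)cc1OCc1ccccc1
F2 | step 6 | 1-[2,4-bis(benzyloxy)-6-(4,4,5,5-tetramethyl-1,3,2-dioxaborolan-2-yl)phenyl]ethan-1-one | CC(=O)c1c(B2OC(C)(C)C(C)(C)O2)cc(OCc2ccccc2)cc1OCc1ccccc1
F3 | step 6 | 1-[2,4-bis(benzyloxy)-6-hydroxyphenyl]ethan-1-one | CC(=O)c1c(O)cc(OCc2ccccc2)cc1OCc1ccccc1
F4 | step 6 | (E)-3-[4-(benzyloxy)-3-iodophenyl]-1-[2,4-bis(benzyloxy)-6-hydroxyphenyl]prop-2-en-1-one | O=C(/C=C/c1ccc(OCc2ccccc2)c(I)c1)c1c(O)cc(OCc2ccccc2)cc1OCc1ccccc1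
F5 | step 6 | racemic 5,7-bis(benzyloxy)-2-[4-(benzyloxy)-3-iodophenyl]chroman-4-one | O=C1CC(c2ccc(OCc3ccccc3)c(I)c2)Oc2cc(OCc3ccccc3)cc(OCc3ccccc3)c21
F6 | step 3 | S-tert-butyl (S)-3-[4-(benzyloxy)-3-iodophenyl]-3-hydroxypropanethioate | CC(C)(C)SC(=O)C[C@H](O)c1ccc(OCc2ccccc2)c(I)c1
F7 | step 3 | (S)-3-[4-(benzyloxy)-3-iodophenyl]-3-hydroxy-N-methoxy-N-methylpropanamide | CON(C)C(=O)C[C@H](O)c1ccc(OCc2ccccc2)c(I)c1
F8 | step 8 | (S)-5,7-bis(benzyloxy)-2-[4-(benzyloxy)-3-(trimethylstannyl)phenyl]chroman-4-one | O=C1C[C@@H](c2ccc(OCc3ccccc3)c([Sn](C)(C)C)c2)Oc2cc(OCc3ccccc3)cc(OCc3ccccc3)c21
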